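**Assumption:** the target is achiral (planar, no stereocentre), so there is no enantiomer to control and the route delivers the single compound drawn.

## Retrosynthetic overview

1. Target ⇒ open the N1–C2 bond of the pyrrole ring and move the C3 bromine back to C2: this gives 1,2-dibromo-4-(2,2-dibromoethenyl)-5-nitrobenzene, with the nitro group as the nitrogen source.
2. gem-Dibromoalkene ⇒ C=C disconnection (Ramirez olefination): 4,5-dibromo-2-nitrobenzaldehyde and CBr4.
3. Nitro-aldehyde ⇒ aryl C–N disconnection (nitration): 3,4-dibromobenzaldehyde.
4. Ring order: the benzene ring is bought with both aryl bromines in place; the pyrrole ring is the only ring formed, in the last step.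

## Route

Step 1
Reactants: 1 3,4-dibromobenzaldehyde
Product: 2 4,5-dibromo-2-nitrobenzaldehyde
Conditions: fuming HNO3 (1.2 equiv), conc. H2SO4, 0 to 10 °C, 2 h; pour on ice; recrystallise from EtOH
Reagents that add atoms: nitric acid, O[N+](=O)[O-]
Why: Electrophilic aromatic nitration (SEAr) is expected mainly at C6, which is para to the 3-bromine, ortho to CHO and not flanked by two substituents, by analogy with other 3-halo- and 3,4-dihalobenzaldehydes; minor isomers are removed by crystallisation.

Step 2
Reactants: 2 4,5-dibromo-2-nitrobenzaldehyde, 3 carbon tetrabromide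
Product: 4 1,2-dibromo-4-(2,2-dibromoethenyl)-5-nitrobenzene
Conditions: CBr4 (1.5 equiv), PPh3 (3.0 equiv), CH2Cl2, 0 °C, 1 h; filter through silica
Reagents that add atoms: carbon tetrabromide, BrC(Br)(Br)Br
Why: Ramirez dibromo-olefination (first stage of the Corey–Fuchs sequence) is fast on electron-poor 2-nitrobenzaldehydes, and the nitro group and aryl bromides are inert to PPh3 at 0 °C.

Step 3
Reactants: 4 1,2-dibromo-4-(2,2-dibromoethenyl)-5-nitrobenzene
Product: 8 2,3,5,6-tetrabromo-1H-indole, via nitrosostyrene 5 (not isolated), via 2,2,5,6-tetrabromo-2H-indole 6 (not isolated), via 2,3,5,6-tetrabromo-3H-indole 7 (not isolated)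
Conditions: 1,2,2,3,4,4-hexamethylphosphetane 1-oxide (15 mol %), PhSiH3 (2.2 equiv), toluene, 100 °C, Ar, dark, 4–8 h
Reagents that add atoms: none
Why: Proposed new method: P(III)/P(V)=O-catalysed deoxygenation takes the nitro group through nitrosoarene 5 to the nitrene level, the nitrogen closes onto the CBr2 carbon (N1–C2 bond, 6π-electrocyclisation) to give 2H-indole 6, one bromine of the gem-dibromide then shifts from C2 to C3 (suprafacial [1,5] shift through a bromiranium-like bridge, driven by rearomatisation of the benzene ring) to give 3H-indole 7, and prototropy gives 8; the closest known reactions are the Cadogan–Sundberg reductive cyclisation of β,β-disubstituted 2-nitrostyrenes and the nitrene cyclisation of the matching aryl azides, where carbon groups migrate from C2 to C3, together with the acid-induced bromine walk between C3 and C2 of bromoindolenines, but a halogen has not been used as the migrating group in such a cyclisation.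

## Compound list

1 | 3,4-dibromobenzaldehyde | O=Cc1ccc(Br)c(Br)c1 | starting material
2 | 4,5-dibromo-2-nitrobenzaldehyde | O=Cc1cc(Br)c(Br)cc1[N+](=O)[O-] | intermediate
3 | carbon tetrabromide | BrC(Br)(Br)Br | starting material
4 | 1,2-dibromo-4-(2,2-dibromoethenyl)-5-nitrobenzene | [O-][N+](=O)c1cc(Br)c(Br)cc1C=C(Br)Br | intermediate
5 | 1,2-dibromo-4-(2,2-dibromoethenyl)-5-nitrosobenzene (the nitrosostyrene) | O=Nc1cc(Br)c(Br)cc1C=C(Br)Br | intermediate
6 | 2,2,5,6-tetrabromo-2H-indole | BrC1(Br)C=C2C=C(Br)C(Br)=CC2=N1 | intermediate
7 | 2,3,5,6-tetrabromo-3H-indole (racemic at C3, transient) | BrC1=Nc2cc(Br)c(Br)cc2C1Br | intermediate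
8 | 2,3,5,6-tetrabromo-1H-indole | Brc1cc2[nH]c(Br)c(Br)c2cc1Br | target

## Summary

Total step count: 3. Longest linear sequence: 3.

Steps most likely to fail:

**Step 3 (the new cyclisation with bromine shift).** The 2H-indole 6 may lose a bromine instead of shifting it, which would give the 2,5,6-tribromoindole, or the phosphine catalyst may be trapped by the gem-dibromoalkene and the reaction stall. The fallback uses known chemistry, sets out from 4 and comes back at 8. The nitro group of 4 is reduced with SnCl2·2H2O in EtOH at 70 °C to 4,5-dibromo-2-(2,2-dibromoethenyl)aniline F4. The ring is then closed by the known Pd(0)/P(t-Bu)3-catalysed intramolecular N-vinylation of ortho-(gem-dibromovinyl)anilines (Pd2(dba)3, P(t-Bu)3·HBF4, K2CO3, toluene, 100 °C), where the bulky phosphine keeps oxidative addition at the ring C–Br bonds reversible, to give 2,5,6-tribromo-1H-indole F5. Bromination at C3 with NBS (1.0 equiv, DMF, 0 °C) gives 8. Any 2,5,6-tribromoindole formed as a by-product in step 3 itself can be taken on to 8 by the same NBS treatment.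

**Step 1 (regiochemistry of the nitration).** Attack at C5 (ortho to the 4-bromine, meta to CHO) or at C2 could give isomers that are hard to remove. The fallback sets out from 1 and comes back at 2. Aldehyde 1 is condensed with MeONH2·HCl and NaOAc in EtOH to (E)-3,4-dibromobenzaldehyde O-methyl oxime F1. Chelation-directed Pd(II) C–H nitration (Pd(OAc)2 cat., AgNO2, K2S2O8, DCE, 110 °C) places the nitro group only ortho to the oxime carbon, at the less hindered C6, to give (E)-4,5-dibromo-2-nitrobenzaldehyde O-methyl oxime F2. Oxime exchange with aqueous formaldehyde and HCl in THF at 60 °C releases 2.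

**Step 2 (Ramirez olefination).** This is the least risky step, but PPh3 could attack the activated bromoarene or the product, and removing the phosphorus residues may cost material. The fallback sets out from 2 and comes back at 4. Aldehyde 2 is condensed with hydrazine hydrate in EtOH at room temperature to (E)-(4,5-dibromo-2-nitrobenzylidene)hydrazine F3. The copper-catalysed olefination of N-unsubstituted hydrazones with polyhaloalkanes (CBr4, CuCl 10 mol %, aq. NH3, DMSO, rt) then gives 4 with loss of nitrogen and no phosphine in the flask.

## Further compounds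

F1 | step 1 | (E)-3,4-dibromobenzaldehyde O-methyl oxime | CO/N=C/c1ccc(Br)c(Br)c1
F2 | step 1 | (E)-4,5-dibromo-2-nitrobenzaldehyde O-methyl oxime | CO/N=C/c1cc(Br)c(Br)cc1[N+](=O)[O-]
F3 | step 2 | (E)-(4,5-dibromo-2-nitrobenzylidene)hydrazine | N/N=C/c1cc(Br)c(Br)cc1[N+](=O)[O-]
F4 | step 3 | 4,5-dibromo-2-(2,2-dibromoethenyl)aniline | Nc1cc(Br)c(Br)cc1C=C(Br)Br
F5 | step 3 | 2,5,6-tribromo-1H-indole | Brc1cc2cc(Br)c(Br)cc2[nH]1
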